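Assumption: the target has no stereocentre (it is achiral), so no enantiocontrol is needed; compounds 1 and 3 are taken as catalogue materials.

**Retrosynthetic overview**
1. Target 8 ⇐ removal of the two B-ring benzyl ethers from 7.
2. 7 ⇐ C8–OMe bond made last, by ortho C–H methoxylation of the free 7-phenol of flavone 5 (key C–O bond).
3. 5 ⇐ O1–C2 cyclodehydration of 1,3-diketone 4, which comes from Claisen condensation of acetophenone 3 with ester 2.
4. Ring order: A and B rings are bought; the pyranone C ring is closed in step 2; the last A-ring oxygen is added in step 3.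

**Route**

Step 1
Reactants: 1 methyl 3,5-dihydroxy-4-methoxybenzoate
Product: 2 methyl 3,5-bis(benzyloxy)-4-methoxybenzoate
Conditions: BnBr (2.3 equiv), K2CO3 (2.5 equiv), DMF, 60 °C, 6 h
Reagents that add atoms: benzyl bromide, BrCc1ccccc1
Why: Williamson ether synthesis on two equivalent phenols; the methyl ester and the aryl methyl ether are inert to K2CO3/DMF.

Step 2
Reactants: 2 methyl 3,5-bis(benzyloxy)-4-methoxybenzoate; 3 1-(2,4-dihydroxy-6-methoxyphenyl)ethan-1-one
Product: 5 2-[3,5-bis(benzyloxy)-4-methoxyphenyl]-7-hydroxy-5-methoxy-4H-chromen-4-one, via diketone 4 (not isolated)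
Conditions: 3, LiHMDS (4.5 equiv), THF, −78 → −10 °C; add 2, then reflux 6 h; 1 M HCl quench, solvent swap; AcOH, H2SO4 (0.5 vol %), 95 °C, 1 h
Reagents that add atoms: none
Why: Claisen condensation of the trilithiated hydroxyacetophenone with the ester gives the C-acylated diketone (reversible O-acylation funnels to the stable diketonate), and acid-catalysed cyclodehydration through the 2-OH closes the pyranone; the 6-OMe becomes 5-OMe and the untouched 4-OH becomes 7-OH.

Step 3
Reactants: 5 2-[3,5-bis(benzyloxy)-4-methoxyphenyl]-7-hydroxy-5-methoxy-4H-chromen-4-one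
Product: 7 2-[3,5-bis(benzyloxy)-4-methoxyphenyl]-7-hydroxy-5,8-dimethoxy-4H-chromen-4-one, via iodonium phenolate 6 (not isolated)
Conditions: MesI(OAc)2 (1.05 equiv), K2CO3 (2.0 equiv), MeOH–CH2Cl2 3:1, 0 °C, 1 h, Ar; then Cu(MeCN)4PF6 (10 mol %), 50 °C, 6 h; dilute HCl work-up
Reagents that add atoms: methanol, CO (gives the 8-OMe of 7); iodomesitylene diacetate, CC(=O)OI(OC(C)=O)c1c(C)cc(C)cc1C (gives the mesityliodonio group of 6 only)
Why: Proposed new method: one-pot ortho C–H methoxylation of a phenol — the 7-phenoxide (a vinylogous carboxylate) attacks MesI(OAc)2 through C8, which is ortho to O7 and O1, para to 5-OMe and unhindered (C6 is shielded by the 5-OMe methyl), giving iodonium phenolate 6 and consuming all I(III) before copper is added; Cu(I) then either forms an aryl–Cu(III)–OMe species that reductively eliminates, or expels MesI to a copper quinonoid carbene that inserts into the O–H of MeOH and tautomerises, and both paths give the C8–OMe bond with mesityl as the non-transferred group; the closest known reaction types are iodonium phenolate formation from acidic phenols with ArI(OAc)2, one-pot arene C–H amination or aryloxylation through unsymmetrical diaryl-λ3-iodanes under Cu(I) catalysis, and metal-catalysed O–H insertion of 1,3-dione iodonium ylides into alcohols.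

Step 4
Reactants: 7 2-[3,5-bis(benzyloxy)-4-methoxyphenyl]-7-hydroxy-5,8-dimethoxy-4H-chromen-4-one
Product: 8 2-(3,5-dihydroxy-4-methoxyphenyl)-7-hydroxy-5,8-dimethoxy-4H-chromen-4-one (CNP0218554.0)
Conditions: H2 (1 atm), 10% Pd/C, EtOAc–MeOH 1:1, rt, 4 h (7 chromatographed first to remove iodomesitylene and copper)
Reagents that add atoms: none
Why: Catalytic hydrogenolysis of the two aryl benzyl ethers; the flavone C2=C3 bond, the carbonyl and the three methyl ethers are untouched at 1 atm and room temperature.

**Compound list**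
1 | methyl 3,5-dihydroxy-4-methoxybenzoate | COC(=O)c1cc(O)c(OC)c(O)c1 | starting material
2 | methyl 3,5-bis(benzyloxy)-4-methoxybenzoate | COC(=O)c1cc(OCc2ccccc2)c(OC)c(OCc2ccccc2)c1 | intermediate
3 | 1-(2,4-dihydroxy-6-methoxyphenyl)ethan-1-one | CC(=O)c1c(O)cc(O)cc1OC | starting material
4 | 1-[3,5-bis(benzyloxy)-4-methoxyphenyl]-3-(2,4-dihydroxy-6-methoxyphenyl)propane-1,3-dione | COc1cc(O)cc(O)c1C(=O)CC(=O)c1cc(OCc2ccccc2)c(OC)c(OCc2ccccc2)c1 | intermediate (not isolated)
5 | 2-[3,5-bis(benzyloxy)-4-methoxyphenyl]-7-hydroxy-5-methoxy-4H-chromen-4-one | COc1cc(O)cc2oc(-c3cc(OCc4ccccc4)c(OC)c(OCc4ccccc4)c3)cc(=O)c12 | intermediate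
6 | 2-[3,5-bis(benzyloxy)-4-methoxyphenyl]-8-(mesityliodonio)-5-methoxy-4-oxo-4H-chromen-7-olate | COc1cc([O-])c([I+]c3c(C)cc(C)cc3C)c2oc(-c3cc(OCc4ccccc4)c(OC)c(OCc4ccccc4)c3)cc(=O)c12 | intermediate (not isolated)
7 | 2-[3,5-bis(benzyloxy)-4-methoxyphenyl]-7-hydroxy-5,8-dimethoxy-4H-chromen-4-one | COc1cc(O)c(OC)c2oc(-c3cc(OCc4ccccc4)c(OC)c(OCc4ccccc4)c3)cc(=O)c12 | intermediate
8 | 2-(3,5-dihydroxy-4-methoxyphenyl)-7-hydroxy-5,8-dimethoxy-4H-chromen-4-one | COc1c(O)cc(-c2cc(=O)c3c(OC)cc(O)c(OC)c3o2)cc1O | target

**Step count**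
Total steps: 4. Longest linear sequence: 4 (1 → 2 → 5 → 7 → 8).

**Three steps most likely to fail, with fallbacks**

Step 3 (proposed new C–H methoxylation). Risks are failure of the copper-mediated C–O coupling, aryl migration from iodine to O7, or reaction at C6. The fallback uses known chemistry and sets out from compound 5. Bromination with NBS (1.0 equiv, DMF, 0 °C), which goes to C8 in 5-O-methylated 7-hydroxyflavones, gives 2-[3,5-bis(benzyloxy)-4-methoxyphenyl]-8-bromo-7-hydroxy-5-methoxy-4H-chromen-4-one F1. Ullmann-type methoxylation (NaOMe in excess, CuBr, DMF–MeOH, 110 °C) then replaces bromide by methoxide. The fallback comes back to the route at compound 7.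

Step 2 (ester Claisen condensation with a free 4-OH, then cyclodehydration). Risks are sluggish C-acylation by the electron-rich ester and partial benzyl ether loss in hot acid. The fallback sets out from compounds 2 and 3 and builds the ring by aldol condensation and oxidative cyclisation instead. DIBAL-H (CH2Cl2, −78 → 0 °C) reduces 2 to [3,5-bis(benzyloxy)-4-methoxyphenyl]methanol F2, and MnO2 (CH2Cl2, rt) oxidises this to 3,5-bis(benzyloxy)-4-methoxybenzaldehyde F3. Claisen–Schmidt condensation of the aldehyde with 3 (50% aq KOH, EtOH, rt, 48 h) gives (E)-3-[3,5-bis(benzyloxy)-4-methoxyphenyl]-1-(2,4-dihydroxy-6-methoxyphenyl)prop-2-en-1-one F4. Oxidative cyclisation with I2 (10 mol %) in DMSO at 120 °C closes the O1–C2 bond. The fallback comes back to the route at compound 5.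

Step 4 (hydrogenolysis). Risks are catalyst poisoning by traces of iodoarene or copper and over-reduction of the C2=C3 bond. The fallback sets out from compound 7 and removes the benzyl groups by acidolysis instead of reduction: TFA with pentamethylbenzene (6 equiv) as benzyl cation scavenger at 40–50 °C, conditions that spare aryl methyl ethers. It makes no new compound F0 and comes back to the route at compound 8.

**Further compounds**
F1 | step 3 | 2-[3,5-bis(benzyloxy)-4-methoxyphenyl]-8-bromo-7-hydroxy-5-methoxy-4H-chromen-4-one | COc1cc(O)c(Br)c2oc(-c3cc(OCc4ccccc4)c(OC)c(OCc4ccccc4)c3)cc(=O)c12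
F2 | step 2 | [3,5-bis(benzyloxy)-4-methoxyphenyl]methanol | OCc1cc(OCc2ccccc2)c(OC)c(OCc2ccccc2)c1
F3 | step 2 | 3,5-bis(benzyloxy)-4-methoxybenzaldehyde | O=Cc1cc(OCc2ccccc2)c(OC)c(OCc2ccccc2)c1
F4 | step 2 | (E)-3-[3,5-bis(benzyloxy)-4-methoxyphenyl]-1-(2,4-dihydroxy-6-methoxyphenyl)prop-2-en-1-one | COc1cc(O)cc(O)c1C(=O)/C=C/c1cc(OCc2ccccc2)c(OC)c(OCc2ccccc2)c1
F0 | step 4 | none | none
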